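**Retrosynthetic overview**

1. Acid 14 ← methyl ester 13 ← aldehyde 10 + enol triflate 12 of (E)-geranylacetone (C3′–C4′ bond, catalytic asymmetric Nozaki–Hiyama–Kishi coupling sets the carbinol centre); 10 ← 5-vinyloxane 9 by hydroformylation.
2. The oxane is the only ring and is made once, in step 4, from acyclic bis-acetate 6 and formaldehyde: C6–C5 by iridium-catalysed allylation of formaldehyde, O1–C2 by alkoxide SN2′ closure. C5 is set by the catalyst and C2 is relayed from it.
3. Enabling feature: the O1–C6H2 unit of the oxane is a formaldehyde unit. It lies between C5, whose side-chain carbons C1′–C2′ can be drawn back to a vinyl group (C5 is then the substituted end of an allyl nucleophile), and C2, which is allylic to the exo-methylene of the acrylate (O1–C2–C(=CH2)–C=O is the retron of an addition–elimination on a 2-(acetoxymethyl)enoate).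
4. 6 ← hex-5-enal 1 + methyl acrylate 2 (Morita–Baylis–Hillman reaction, acetate transposition, branched allylic C–H acetoxylation).

Key step: step 4

Assumption: the absolute sense of induction of the chiral ligands in steps 4 and 7 is assigned by analogy with related couplings; both ligands exist in either enantiomeric form, and the antipode is used if the sense proves opposite. Hex-5-enal and (E)-geranylacetone are taken as commercial single isomers.

**Step 1**
Reactants: 1 hex-5-enal; 2 methyl acrylate
Product: 3 methyl 3-hydroxy-2-methylideneoct-7-enoate (racemic)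
Conditions: DABCO (0.3 equiv), MeOH, rt
Reagents that add atoms: none
Why: Morita–Baylis–Hillman reaction, in which the DABCO–acrylate zwitterion adds to the unhindered aliphatic aldehyde while the terminal alkene is inert; the carbinol centre forms racemic and is erased in step 2.

**Step 2**
Reactants: 3 methyl 3-hydroxy-2-methylideneoct-7-enoate
Product: 5 methyl (2E)-2-[(acetyloxy)methyl]octa-2,7-dienoate, via secondary acetate 4 (not isolated)
Conditions: Ac2O, Et3N, DMAP (cat.), CH2Cl2, 0 °C; then DABCO (0.2 equiv), THF, reflux
Reagents that add atoms: acetic anhydride, CC(=O)OC(C)=O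
Why: Acetylation followed by the known DABCO-mediated 1,3-transposition of Baylis–Hillman acetates (SN2′ addition of the amine, return of acetate at the primary carbon) should give the thermodynamically favoured conjugated (E)-enoate; no stereocentre remains.

**Step 3**
Reactants: 5 methyl (2E)-2-[(acetyloxy)methyl]octa-2,7-dienoate
Product: 6 methyl (2E)-6-(acetyloxy)-2-[(acetyloxy)methyl]octa-2,7-dienoate (racemic at C6)
Conditions: Pd(OAc)2/1,2-bis(phenylsulfinyl)ethane (10 mol %), p-benzoquinone (2 equiv), AcOH, 1,4-dioxane, 45 °C
Reagents that add atoms: acetic acid, CC(=O)O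
Why: Branched-selective allylic C–H acetoxylation of a terminal alkene through a π-allyl complex of divalent palladium with quinone-promoted C–O bond formation at the internal carbon; the electron-poor trisubstituted enoate should not engage, and the new centre may be racemic because step 4 is stereoconvergent.

**Step 4**
Reactants: 6 methyl (2E)-6-(acetyloxy)-2-[(acetyloxy)methyl]octa-2,7-dienoate; 7 formaldehyde (as paraformaldehyde)
Product: 9 methyl 2-[(2R,5R)-5-ethenyloxan-2-yl]prop-2-enoate, via hydroxy acetate 8 (not isolated)
Conditions: Ir(η3-C3H5)[(R)-SEGPHOS](κC,κO-4-cyano-3-nitrobenzoate) (5 mol %; from [Ir(cod)Cl]2, the ligand, the acid and allyl acetate), (CH2O)n (3 equiv), i-PrOH (2 equiv), K3PO4 (10 mol %), THF, 60 °C; then Cs2CO3 (3 equiv), 40 °C, same flask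
Reagents that add atoms: none
Why: Proposed new method: a reductive allyl–formaldehyde coupling interrupted by ring closure, in which ionisation of the secondary allylic acetate of 6 by monovalent iridium (both enantiomers converge) gives a cyclometalated π-allyl complex of trivalent iridium that adds through its (E)-σ-allyl form and a closed chair transition state to formaldehyde at the substituted allyl terminus, the SEGPHOS ligand choosing between the enantiotopic π-faces of the allyl and so fixing the (R)-centre of 8 by catalyst control, while isopropanol supplies the hydride that regenerates the catalyst. The primary alkoxide of 8 then adds 6-exo-trig to the β-carbon of the (2E)-2-(acetoxymethyl)enoate and the ester enolate expels acetate (E1cB, overall SN2′), which closes the oxane and uncovers the exo-methylene ester in the same event. The ring closes through a chair in which the vinyl group and the forming acrylate arm are both equatorial, so the catalyst-set centre relays the 2,5-trans relation to C2 by substrate control. The closest known reaction types are the iridium-catalysed, isopropanol-mediated coupling of branched allylic acetates with formaldehyde and the alkoxide SN2′ substitution of rearranged Baylis–Hillman acetates; their union in one flask on a substrate that carries two allylic acetates is new. The step needs chemoselective ionisation of the secondary acetate next to the monosubstituted vinyl group over the primary acetate on the trisubstituted acceptor alkene, which the much better coordination of monovalent iridium to a terminal alkene should secure, and the conjugate acceptor is left untouched until the carbonate base is added.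

**Step 5**
Reactants: 9 methyl 2-[(2R,5R)-5-ethenyloxan-2-yl]prop-2-enoate
Product: 10 methyl 2-[(2R,5R)-5-(3-oxopropyl)oxan-2-yl]prop-2-enoate
Conditions: Rh(acac)(CO)2 (1 mol %), BIPHEPHOS (2 mol %), CO/H2 (1:1, 5 bar), toluene, 60 °C
Reagents that add atoms: carbon monoxide, [C-]#[O+]
Why: Linear-selective rhodium/bisphosphite hydroformylation of the monosubstituted vinyl group, whose α-branch and the wide-bite-angle ligand direct the formyl group to the terminus, while the 1,1-disubstituted electron-poor acrylate alkene should react far more slowly; no stereocentre is formed or touched.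

**Step 6**
Reactants: 11 (E)-geranylacetone
Product: 12 (5E)-6,10-dimethylundeca-1,5,9-trien-2-yl trifluoromethanesulfonate
Conditions: LiN(i-Pr)2 (LDA), THF, −78 °C; then PhNTf2, −78 → 0 °C
Reagents that add atoms: N-phenylbis(trifluoromethanesulfonimide), O=S(=O)(N(c1ccccc1)S(=O)(=O)C(F)(F)F)C(F)(F)F
Why: Kinetic deprotonation of the methyl ketone at the methyl group and O-sulfonylation of the terminal enolate (enol triflate formation); no stereocentre is involved and the (E)-alkene is untouched.

**Step 7**
Reactants: 10 methyl 2-[(2R,5R)-5-(3-oxopropyl)oxan-2-yl]prop-2-enoate; 12 (5E)-6,10-dimethylundeca-1,5,9-trien-2-yl trifluoromethanesulfonate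
Product: 13 methyl 2-[(2R,5S)-5-[(3R,7E)-3-hydroxy-8,12-dimethyl-4-methylidenetrideca-7,11-dien-1-yl]oxan-2-yl]prop-2-enoate
Conditions: CrCl2 (10 mol %), (S)-N-[2-(4-isopropyl-4,5-dihydro-1,3-oxazol-2-yl)-6-methylphenyl]methanesulfonamide (11 mol %), 1,8-bis(dimethylamino)naphthalene (11 mol %), NiCl2·(2,9-dimethyl-1,10-phenanthroline) (2 mol %), Mn (2 equiv), Zr(Cp)2Cl2 (1 equiv), LiCl (2 equiv), MeCN, rt; aqueous work-up
Reagents that add atoms: none
Why: Catalytic asymmetric Nozaki–Hiyama–Kishi coupling, in which the alkenyl triflate is activated by nickel, transferred to chromium and added to the aldehyde as an alkenyl species of trivalent chromium bound to the chiral sulfonamide, which should set the (R)-carbinol by catalyst control because the ring centres are remote; esters and the acrylate are tolerated by organochromium reagents.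

**Step 8**
Reactants: 13 methyl 2-[(2R,5S)-5-[(3R,7E)-3-hydroxy-8,12-dimethyl-4-methylidenetrideca-7,11-dien-1-yl]oxan-2-yl]prop-2-enoate
Product: 14 2-[(2R,5S)-5-[(3R,7E)-3-hydroxy-8,12-dimethyl-4-methylidenetrideca-7,11-dien-1-yl]oxan-2-yl]prop-2-enoic acid
Conditions: LiOH·H2O, THF/H2O (3:1), 0 °C → rt; then 1 M HCl to pH 3–4
Reagents that add atoms: lithium hydroxide (its oxygen becomes the acid OH), [Li+].[OH-]
Why: Saponification of the methyl ester at low temperature, where acyl substitution should outrun conjugate addition to the α-substituted acrylate; no stereocentre carries an acidic hydrogen, so none is touched.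

**Compound list**

1 | hex-5-enal | C=CCCCC=O | starting material
2 | methyl acrylate | C=CC(=O)OC | starting material
3 | methyl 3-hydroxy-2-methylideneoct-7-enoate (racemic) | C=CCCCC(O)C(=C)C(=O)OC | intermediate
4 | methyl 3-(acetyloxy)-2-methylideneoct-7-enoate (racemic, not isolated) | C=CCCCC(OC(C)=O)C(=C)C(=O)OC | intermediate
5 | methyl (2E)-2-[(acetyloxy)methyl]octa-2,7-dienoate | C=CCCC/C=C(\COC(C)=O)C(=O)OC | intermediate
6 | methyl (2E)-6-(acetyloxy)-2-[(acetyloxy)methyl]octa-2,7-dienoate (racemic at C6) | C=CC(OC(C)=O)CC/C=C(\COC(C)=O)C(=O)OC | intermediate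
7 | formaldehyde (used as paraformaldehyde) | C=O | starting material
8 | methyl (2E,6R)-2-[(acetyloxy)methyl]-6-(hydroxymethyl)octa-2,7-dienoate (not isolated) | OC[C@@H](C=C)CC/C=C(\COC(C)=O)C(=O)OC | intermediate
9 | methyl 2-[(2R,5R)-5-ethenyloxan-2-yl]prop-2-enoate | C=C[C@H]1CC[C@H](C(=C)C(=O)OC)OC1 | intermediate
10 | methyl 2-[(2R,5R)-5-(3-oxopropyl)oxan-2-yl]prop-2-enoate | O=CCC[C@H]1CC[C@H](C(=C)C(=O)OC)OC1 | intermediate
11 | (E)-geranylacetone, (5E)-6,10-dimethylundeca-5,9-dien-2-one | CC(=O)CC/C=C(\C)CCC=C(C)C | starting material
12 | (5E)-6,10-dimethylundeca-1,5,9-trien-2-yl trifluoromethanesulfonate | C=C(OS(=O)(=O)C(F)(F)F)CC/C=C(\C)CCC=C(C)C | intermediate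
13 | methyl 2-[(2R,5S)-5-[(3R,7E)-3-hydroxy-8,12-dimethyl-4-methylidenetrideca-7,11-dien-1-yl]oxan-2-yl]prop-2-enoate | C=C(CC/C=C(\C)CCC=C(C)C)[C@H](O)CC[C@H]1CC[C@H](C(=C)C(=O)OC)OC1 | intermediate
14 | 2-[(2R,5S)-5-[(3R,7E)-3-hydroxy-8,12-dimethyl-4-methylidenetrideca-7,11-dien-1-yl]oxan-2-yl]prop-2-enoic acid | C=C(CC/C=C(\C)CCC=C(C)C)[C@H](O)CC[C@H]1CC[C@H](C(=C)C(=O)O)OC1 | target

**Step count**

Total steps: 8. Longest linear sequence: 7 (steps 1–5, 7, 8); step 6 is the one-step side branch.

**Steps most likely to fail**

Step 4 (proposed new method). What may go wrong: ionisation of the primary allylic acetate on the enoate instead of the secondary one, conjugate addition of isopropanol before the internal alcohol exists, or ring closure with poor trans selectivity. The fallback decouples the events with known chemistry and installs the exo-methylene last. It sets out from 1 and returns at 9.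
- Hex-5-enal 1 is olefinated (trimethyl phosphonoacetate, LiCl, DBU, MeCN, Horner–Wadsworth–Emmons) to methyl (2E)-octa-2,7-dienoate F1.
- The palladium/bis-sulfoxide allylic acetoxylation of step 3 gives methyl (2E)-6-(acetyloxy)octa-2,7-dienoate F2.
- The known iridium/SEGPHOS coupling with paraformaldehyde and isopropanol, now on a substrate with a single allylic acetate, gives methyl (2E,6R)-6-(hydroxymethyl)octa-2,7-dienoate F3, which is isolated.
- KOt-Bu (cat.), THF, 0 °C → rt closes it by equilibrating oxa-Michael addition to the diequatorial methyl 2-[(2R,5R)-5-ethenyloxan-2-yl]acetate F4.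
- α-Methylenation (LDA, −78 °C, then dimethylmethylideneammonium iodide) gives the Mannich base methyl 3-(dimethylamino)-2-[(2R,5R)-5-ethenyloxan-2-yl]propanoate F5; MeI converts it into the ammonium salt [2-[(2R,5R)-5-ethenyloxan-2-yl]-3-methoxy-3-oxopropyl]trimethylammonium iodide F6, and NaHCO3 eliminates this to 9.

Step 7. What may go wrong: poor facial selectivity at the new carbinol, since the catalyst must act alone with the ring centres remote, and reductive loss of the triflate. The fallback replaces catalyst-controlled C–C bond formation by reagent-controlled ketone reduction. It sets out from 10 and 12 and returns at 13.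
- The coupling is run without chiral ligand (CrCl2 in excess, NiCl2 cat., DMF, rt) to the carbinol-epimeric mixture methyl 2-[(2R,5S)-5-[(3RS,7E)-3-hydroxy-8,12-dimethyl-4-methylidenetrideca-7,11-dien-1-yl]oxan-2-yl]prop-2-enoate F7.
- Dess–Martin periodinane (NaHCO3, CH2Cl2) oxidises it to methyl 2-[(2R,5R)-5-[(7E)-8,12-dimethyl-4-methylidene-3-oxotrideca-7,11-dien-1-yl]oxan-2-yl]prop-2-enoate F8.
- Corey–Bakshi–Shibata reduction ((S)-2-methyl-CBS-oxazaborolidine, catecholborane, toluene, −78 °C), with the alkenyl group as the large substituent, should give 13.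

Step 5. What may go wrong: formation of the branched aldehyde, or hydroformylation or hydrogenation of the acrylate alkene. The fallback by-passes aldehyde 10 and step 7. It sets out from 9 (with 12) and returns at 13.
- Hydroboration of the vinyl group (9-BBN-H, THF, 0 °C → rt) gives methyl 2-[(2R,5S)-5-[2-(9-borabicyclo[3.3.1]nonan-9-yl)ethyl]oxan-2-yl]prop-2-enoate F9.
- Carbonylative Suzuki–Miyaura coupling with triflate 12 (Pd(PPh3)4, zerovalent palladium, K3PO4, CO 1 atm, dioxane, rt) gives enone F8, which is reduced as in the fallback for step 7 to 13.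

**Further compounds**

F1 | step 4 | methyl (2E)-octa-2,7-dienoate | C=CCCC/C=C/C(=O)OC
F2 | step 4 | methyl (2E)-6-(acetyloxy)octa-2,7-dienoate (racemic) | C=CC(OC(C)=O)CC/C=C/C(=O)OC
F3 | step 4 | methyl (2E,6R)-6-(hydroxymethyl)octa-2,7-dienoate | OC[C@@H](C=C)CC/C=C/C(=O)OC
F4 | step 4 | methyl 2-[(2R,5R)-5-ethenyloxan-2-yl]acetate | C=C[C@H]1CC[C@H](CC(=O)OC)OC1
F5 | step 4 | methyl 3-(dimethylamino)-2-[(2R,5R)-5-ethenyloxan-2-yl]propanoate (both epimers at the α-carbon) | C=C[C@H]1CC[C@H](C(CN(C)C)C(=O)OC)OC1
F6 | step 4 | [2-[(2R,5R)-5-ethenyloxan-2-yl]-3-methoxy-3-oxopropyl]trimethylammonium iodide (both epimers at the α-carbon) | C=C[C@H]1CC[C@H](C(C[N+](C)(C)C)C(=O)OC)OC1.[I-]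
F7 | step 7 | methyl 2-[(2R,5S)-5-[(3RS,7E)-3-hydroxy-8,12-dimethyl-4-methylidenetrideca-7,11-dien-1-yl]oxan-2-yl]prop-2-enoate | C=C(CC/C=C(\C)CCC=C(C)C)C(O)CC[C@H]1CC[C@H](C(=C)C(=O)OC)OC1
F8 | step 7 | methyl 2-[(2R,5R)-5-[(7E)-8,12-dimethyl-4-methylidene-3-oxotrideca-7,11-dien-1-yl]oxan-2-yl]prop-2-enoate | C=C(CC/C=C(\C)CCC=C(C)C)C(=O)CC[C@H]1CC[C@H](C(=C)C(=O)OC)OC1
F9 | step 5 | methyl 2-[(2R,5S)-5-[2-(9-borabicyclo[3.3.1]nonan-9-yl)ethyl]oxan-2-yl]prop-2-enoate | B1(C2CCCC1CCC2)CC[C@H]3CC[C@H](C(=C)C(=O)OC)OC3
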